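**Assumption:** the target has no stereocentres, so "single enantiomer" is taken to mean the single all-E (2E,6E,10E,14E,18E) geometric isomer. The route has not been run experimentally; it rests on standard menaquinone and polyprenol chemistry.

## Retrosynthetic overview

1. The quinone is unmasked last by CAN oxidation of a 1,4-dimethoxynaphthalene; the C3–C1' bond comes from a naphthyl cuprate and all-E hexaprenyl bromide.
2. The C30 bromide is assembled from two farnesol-derived C15 halves by allylic sulfone alkylation and Pd-catalysed desulfonylation.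
3. The bromonaphthalene comes from 2,8-dimethyl-1-naphthol by para-oxidation, reductive methylation and bromination.
4. The oxygenated ring of the naphthol (the only ring formed) is closed by an intramolecular aldol condensation/aromatisation of a keto-aldehyde made from 2-bromo-m-xylene.
5. The benzene ring is purchased; all five E-alkenes come from (2E,6E)-farnesol and one E-selective SeO2 oxidation.

## Route

### Naphthalene core

**Step 1**
Reactants: 1, 2-bromo-1,3-dimethylbenzene
Product: 2, 2-bromo-1-(bromomethyl)-3-methylbenzene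
Conditions: NBS (0.95 equiv), AIBN cat., PhCF3, 80 °C
Reagents that add atoms: N-bromosuccinimide, O=C1CCC(=O)N1Br
Why: Wohl–Ziegler radical benzylic bromination; the two methyls are equivalent and sub-stoichiometric NBS limits dibromination.

**Step 2**
Reactants: 2, 2-bromo-1-(bromomethyl)-3-methylbenzene
Product: 3, 2-bromo-1-methyl-3-(prop-2-en-1-yl)benzene
Conditions: vinylMgBr, CuI (10 mol %), THF, 0 °C → rt
Reagents that add atoms: vinylmagnesium bromide, C=C[Mg]Br
Why: Cu-catalysed sp3–sp2 Grignard cross-coupling occurs at the benzylic bromide and leaves the aryl bromide untouched.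

**Step 3**
Reactants: 3, 2-bromo-1-methyl-3-(prop-2-en-1-yl)benzene
Product: 4, 1-[2-methyl-6-(prop-2-en-1-yl)phenyl]propan-1-one
Conditions: n-BuLi, THF, −78 °C; then EtC(O)N(OMe)Me, −78 → 0 °C; aq NH4Cl
Reagents that add atoms: N-methoxy-N-methylpropanamide, CCC(=O)N(C)OC
Why: Br/Li exchange followed by Weinreb ketone synthesis; the chelated tetrahedral intermediate prevents over-addition.

**Step 4**
Reactants: 4, 1-[2-methyl-6-(prop-2-en-1-yl)phenyl]propan-1-one
Product: 5, 2-(3-methyl-2-propanoylphenyl)acetaldehyde (used crude)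
Conditions: O3, CH2Cl2/MeOH, −78 °C; then Me2S, −78 °C → rt
Reagents that add atoms: ozone, [O-][O+]=O
Why: Ozonolysis with reductive work-up cleaves only the terminal alkene, giving the 1,5-keto-aldehyde needed for ring closure.

**Step 5 (key ring closure)**
Reactants: 5, 2-(3-methyl-2-propanoylphenyl)acetaldehyde
Product: 6, 2,8-dimethylnaphthalen-1-ol
Conditions: KOH (2 equiv), degassed EtOH, 0 °C → rt, Ar, high dilution; then 1 M HCl
Reagents that add atoms: none
Why: Intramolecular aldol condensation: the propanoyl enolate attacks the aldehyde (6-ring), then E1cB dehydration and tautomerisation give the naphthol irreversibly. The ketone carbon becomes C1 next to the peri-methyl, which fixes the 2,8-pattern.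

**Step 6**
Reactants: 6, 2,8-dimethylnaphthalen-1-ol
Product: 7, 2,8-dimethylnaphthalene-1,4-dione
Conditions: Fremy's salt (2.5 equiv), KH2PO4 buffer, acetone/H2O, rt
Reagents that add atoms: potassium nitrosodisulfonate, [K+].[K+].[O]N(S(=O)(=O)[O-])S(=O)(=O)[O-]
Why: Teuber oxidation converts a 1-naphthol with a free para position to the 1,4-quinone, as for 2-methyl-1-naphthol to menadione.

**Step 7**
Reactants: 7, 2,8-dimethylnaphthalene-1,4-dione
Product: 8, 1,4-dimethoxy-2,8-dimethylnaphthalene
Conditions: Na2S2O4, Bu4NBr, THF/H2O, rt; then aq KOH, Me2SO4, rt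
Reagents that add atoms: dimethyl sulfate, COS(=O)(=O)OC
Why: One-pot reductive methylation: dithionite gives the hydroquinone, which is O-methylated twice under phase-transfer Williamson conditions.

**Step 8**
Reactants: 8, 1,4-dimethoxy-2,8-dimethylnaphthalene
Product: 9, 2-bromo-1,4-dimethoxy-3,5-dimethylnaphthalene
Conditions: Br2 (1.0 equiv), CH2Cl2, 0 °C, dark
Reagents that add atoms: bromine, BrBr
Why: Electrophilic aromatic bromination goes to C3, the only free position on the doubly methoxy-activated ring.

### All-E hexaprenyl bromide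

**Step 9**
Reactants: 10, (2E,6E)-farnesol
Product: 11, (2E,6E)-farnesyl bromide
Conditions: PBr3 (0.4 equiv), Et2O, −10 °C; used directly
Reagents that add atoms: phosphorus tribromide, BrP(Br)Br
Why: Low-temperature conversion of a primary allylic alcohol to the bromide keeps the 2E geometry.

**Step 10**
Reactants: 11, (2E,6E)-farnesyl bromide
Product: 12, (2E,6E)-farnesyl phenyl sulfone
Conditions: PhSO2Na, DMF, rt
Reagents that add atoms: sodium benzenesulfinate, [Na+].[O-]S(=O)c1ccccc1
Why: SN2 S-alkylation of sulfinate gives the primary allylic sulfone with the E-alkenes unchanged.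

**Step 11**
Reactants: 10, (2E,6E)-farnesol
Product: 13, tert-butyl(diphenyl){[(2E,6E)-3,7,11-trimethyldodeca-2,6,10-trien-1-yl]oxy}silane
Conditions: TBDPSCl, imidazole, DMF, rt
Reagents that add atoms: tert-butyl(chloro)diphenylsilane, CC(C)(C)[Si](Cl)(c1ccccc1)c1ccccc1
Why: Silylation gives an ether that survives SeO2/acid, organolithium and hydride conditions.

**Step 12**
Reactants: 13, farnesyl TBDPS ether
Product: 14, (2E,6E,10E)-12-[(tert-butyldiphenylsilyl)oxy]-2,6,10-trimethyldodeca-2,6,10-trien-1-ol
Conditions: SeO2 (0.2 equiv), t-BuOOH (3 equiv), salicylic acid cat., CH2Cl2, 0 °C → rt; then NaBH4, MeOH, 0 °C; recycle recovered 13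
Reagents that add atoms: selenium dioxide, O=[Se]=O, with tert-butyl hydroperoxide, CC(C)(C)OO (oxygen source)
Why: Sharpless catalytic Riley oxidation (ene/[2,3]-shift) hydroxylates the E-methyl of the most electron-rich terminal alkene, giving the (E)-allylic alcohol; NaBH4 returns over-oxidised enal.

**Step 13**
Reactants: 14, the ω-hydroxy TBDPS ether
Product: 15, {[(2E,6E,10E)-12-bromo-3,7,11-trimethyldodeca-2,6,10-trien-1-yl]oxy}(tert-butyl)diphenylsilane
Conditions: CBr4, PPh3, CH2Cl2, 0 °C
Reagents that add atoms: carbon tetrabromide, BrC(Br)(Br)Br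
Why: Appel bromination is neutral, so the silyl ether and alkene geometry are preserved.

**Step 14**
Reactants: 12, (2E,6E)-farnesyl phenyl sulfone; 15, the ω-bromo TBDPS ether
Product: 16, TBDPS ether of (2E,6E,10E,14E,18E)-3,7,11,15,19,23-hexamethyl-13-(phenylsulfonyl)tetracosa-2,6,10,14,18,22-hexaen-1-ol (racemic at C13)
Conditions: 12, n-BuLi, THF/DMPU, −78 °C; then 15, −78 → −40 °C
Reagents that add atoms: none (both partners are numbered reactants)
Why: Alkylation of the α-sulfonyl allylic carbanion at the primary allylic bromide joins the two C15 units; the transient C13 stereocentre is removed in the next step.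

**Step 15**
Reactants: 16, the C30 sulfone
Product: 17, TBDPS ether of (2E,6E,10E,14E,18E)-3,7,11,15,19,23-hexamethyltetracosa-2,6,10,14,18,22-hexaen-1-ol
Conditions: PdCl2(dppp) (5 mol %), LiEt3BH, THF, 0 °C
Reagents that add atoms: none
Why: Pd-catalysed reductive desulfonylation delivers hydride to the less substituted π-allyl terminus, keeping the C14=C15 alkene in place and E.

**Step 16**
Reactants: 17, hexaprenyl TBDPS ether
Product: 18, (2E,6E,10E,14E,18E)-3,7,11,15,19,23-hexamethyltetracosa-2,6,10,14,18,22-hexaen-1-ol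
Conditions: TBAF, THF, rt
Reagents that add atoms: none
Why: Fluoride cleaves the Si–O bond without affecting the polyene.

**Step 17**
Reactants: 18, all-E hexaprenol
Product: 19, (2E,6E,10E,14E,18E)-1-bromo-3,7,11,15,19,23-hexamethyltetracosa-2,6,10,14,18,22-hexaene
Conditions: PBr3 (0.4 equiv), Et2O, −10 °C; used immediately
Reagents that add atoms: phosphorus tribromide, BrP(Br)Br
Why: Same low-temperature allylic bromination as step 9, with 2E retained.

### Union

**Step 18**
Reactants: 9, 2-bromo-1,4-dimethoxy-3,5-dimethylnaphthalene (2 equiv); 19, hexaprenyl bromide (limiting)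
Product: 20, 2-[(2E,6E,10E,14E,18E)-3,7,11,15,19,23-hexamethyltetracosa-2,6,10,14,18,22-hexaen-1-yl]-1,4-dimethoxy-3,5-dimethylnaphthalene
Conditions: 9, n-BuLi, THF, −78 °C; CuBr·SMe2 (0.5 equiv per ArLi); then 19, −78 → 0 °C
Reagents that add atoms: none (both partners are numbered reactants)
Why: Br/Li exchange and transmetalation give a diaryl cuprate that displaces the allylic bromide by SN2 (α) with retention of the 2'E alkene; regiochemistry is fixed by the bromine position.

**Step 19**
Reactants: 20, the hexaprenyl dimethoxynaphthalene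
Product: 21, target, 2,8-dimethyl-3-[(all-E)-hexaprenyl]naphthalene-1,4-dione
Conditions: CAN (2.5 equiv), MeCN/CH2Cl2/H2O, 0 °C, 20 min
Reagents that add atoms: water, O (supplies the quinone oxygens as MeOH is lost)
Why: Ce(IV) oxidative demethylation of the p-dimethoxyarene gives the quinone faster than it attacks the isolated trisubstituted alkenes.

## Compound list

1 | 2-bromo-1,3-dimethylbenzene | Cc1cccc(C)c1Br | starting material
2 | 2-bromo-1-(bromomethyl)-3-methylbenzene | Cc1cccc(CBr)c1Br | intermediate
3 | 2-bromo-1-methyl-3-(prop-2-en-1-yl)benzene | Cc1cccc(CC=C)c1Br | intermediate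
4 | 1-[2-methyl-6-(prop-2-en-1-yl)phenyl]propan-1-one | CCC(=O)c1c(C)cccc1CC=C | intermediate
5 | 2-(3-methyl-2-propanoylphenyl)acetaldehyde | CCC(=O)c1c(C)cccc1CC=O | intermediate
6 | 2,8-dimethylnaphthalen-1-ol | Cc1ccc2cccc(C)c2c1O | intermediate
7 | 2,8-dimethylnaphthalene-1,4-dione | CC1=CC(=O)c2cccc(C)c2C1=O | intermediate
8 | 1,4-dimethoxy-2,8-dimethylnaphthalene | COc1cc(C)c(OC)c2c(C)cccc12 | intermediate
9 | 2-bromo-1,4-dimethoxy-3,5-dimethylnaphthalene | COc1c(Br)c(C)c(OC)c2c(C)cccc12 | intermediate
10 | (2E,6E)-farnesol | CC(C)=CCC/C(C)=C/CC/C(C)=C/CO | starting material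
11 | (2E,6E)-farnesyl bromide | CC(C)=CCC/C(C)=C/CC/C(C)=C/CBr | intermediate
12 | (2E,6E)-farnesyl phenyl sulfone | CC(C)=CCC/C(C)=C/CC/C(C)=C/CS(=O)(=O)c1ccccc1 | intermediate
13 | (2E,6E)-farnesyl TBDPS ether | CC(C)=CCC/C(C)=C/CC/C(C)=C/CO[Si](c1ccccc1)(c1ccccc1)C(C)(C)C | intermediate
14 | (2E,6E,10E)-12-(TBDPS-oxy)-2,6,10-trimethyldodeca-2,6,10-trien-1-ol | OC/C(C)=C/CC/C(C)=C/CC/C(C)=C/CO[Si](c1ccccc1)(c1ccccc1)C(C)(C)C | intermediate
15 | (2E,6E,10E)-12-bromo-3,7,11-trimethyldodeca-2,6,10-trien-1-yl TBDPS ether | BrC/C(C)=C/CC/C(C)=C/CC/C(C)=C/CO[Si](c1ccccc1)(c1ccccc1)C(C)(C)C | intermediate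
16 | 13-(phenylsulfonyl) all-E hexaprenyl TBDPS ether (racemic at C13) | CC(C)=CCC/C(C)=C/CC/C(C)=C/C(C/C(C)=C/CC/C(C)=C/CC/C(C)=C/CO[Si](c1ccccc1)(c1ccccc1)C(C)(C)C)S(=O)(=O)c1ccccc1 | intermediate
17 | all-E hexaprenyl TBDPS ether | CC(C)=CCC/C(C)=C/CC/C(C)=C/CC/C(C)=C/CC/C(C)=C/CC/C(C)=C/CO[Si](c1ccccc1)(c1ccccc1)C(C)(C)C | intermediate
18 | all-E hexaprenol | CC(C)=CCC/C(C)=C/CC/C(C)=C/CC/C(C)=C/CC/C(C)=C/CC/C(C)=C/CO | intermediate
19 | all-E hexaprenyl bromide | CC(C)=CCC/C(C)=C/CC/C(C)=C/CC/C(C)=C/CC/C(C)=C/CC/C(C)=C/CBr | intermediate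
20 | 2-(all-E-hexaprenyl)-1,4-dimethoxy-3,5-dimethylnaphthalene | CC(C)=CCC/C(C)=C/CC/C(C)=C/CC/C(C)=C/CC/C(C)=C/CC/C(C)=C/Cc1c(C)c(OC)c2c(C)cccc2c1OC | intermediate
21 | 2,8-dimethyl-3-(all-E-hexaprenyl)naphthalene-1,4-dione (CID101244058) | CC(C)=CCC/C(C)=C/CC/C(C)=C/CC/C(C)=C/CC/C(C)=C/CC/C(C)=C/CC1=C(C)C(=O)c2c(C)cccc2C1=O | target

## Summary

**Total step count:** 19

**Longest linear sequence:** 10 steps (steps 1–8, then 18 and 19). The chain branch from farnesol through 13 is 9 steps (11–19).

**Steps most likely to fail, with fallbacks:**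

1. **Step 5, intramolecular aldol/aromatisation.** The more acidic aryl-acetaldehyde may self-condense or form an isochromene. Fallback: close the ring by ring-closing metathesis. Add the aryllithium from 3 to methacrolein, oxidise to 1-(2-allyl-6-methylphenyl)-2-methylprop-2-en-1-one, and treat with Grubbs II; the resulting naphthalen-1(4H)-one tautomerises to 6.
2. **Step 12, SeO2 allylic oxidation.** Conversion is modest and internal alkenes or the enal can compete. Fallback: functionalise the terminus by the van Tamelen sequence instead. Terminal bromohydrin (NBS/H2O) → epoxide → HIO4 cleavage to the trisnor aldehyde → Wittig with Ph3P=C(Me)CO2Et (E-selective) → DIBAL gives 14.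
3. **Step 18, cuprate allylation.** SN2' attack, loss of 2'E geometry or biaryl homocoupling are possible. Fallback: reverse the polarity. Convert 19 to the hexaprenyl tributylstannane (Bu3SnLi) and add it to quinone 7 with BF3·OEt2 at −78 °C, then Ag2O. C3 is the only free quinone position, and this also removes steps 7, 8 and 19.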